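**Retrosynthetic overview**

- Punaglandin 8 (prostanoid numbering, 7S,8R,12S) comes from acetylation of the C7 hydroxyl. Before that, a C7 silyl ether that is needed only for the ring-forming step is removed.
- C8-C12 disconnection: the chlorocyclopentenone is made in one operation from a flat 2-furylcarbinol by a Piancatelli rearrangement, followed in the same flask by equilibration of C8. The furan skeleton becomes the carbocycle through a 4π-conrotatory closure. This parallels the allene oxide/oxidopentadienyl cation closure assumed for marine prostanoids.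
- Enabling feature: the ring C8-C9(=O)-C10(Cl)=C11-C12(OH) is a 4-hydroxycyclopent-2-enone, an isomer of a 2-furylcarbinol. C9-C12 are furan C2-C5 (Cl on C3, octenyl chain on C5, ring O = the later C9 ketone O) and C8 is the carbinol carbon.
- C8-C9 disconnection: a 3-chloro-5-octenyl-2-furyllithium (from 3-bromofuran) adds to an (S)-alpha-silyloxy aldehyde (from (R)-glyceraldehyde acetonide by a Z-selective Wittig reaction). C7 is the only stereocentre carried in.
- Ring order: the furan is bought, and the cyclopentenone is the only ring formed (step 11).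

Key step: step 11

Remark: prostanoid numbering is used throughout (C1 = ester carbonyl, C8 and C12 = ring carbons bearing the two chains). In the target the C12 hydroxyl is cis to the C7 carbon, so the two carbon chains are trans.

**Step 1**
Reactants: 1 (R)-2,2-dimethyl-1,3-dioxolane-4-carbaldehyde; 2 (4-carboxybutyl)triphenylphosphonium bromide
Product: 5 methyl (5Z)-6-[(4S)-2,2-dimethyl-1,3-dioxolan-4-yl]hex-5-enoate, via ylide carboxylate 3 (not isolated), via sodium carboxylate 4 (not isolated)
Conditions: NaN(SiMe3)2 (2 equiv per 2), THF, 0 °C; 1, −78 °C to 23 °C; then MeI, DMF, 23 °C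
Reagents that add atoms: iodomethane CI
Why: Wittig olefination with a non-stabilised ylide under lithium-free conditions should give the Z alkene by kinetic control, the dioxolane stereocentre (future C7, from the chiral pool) is not touched, and the sodium carboxylate is O-methylated by SN2 in the same flask.

**Step 2**
Reactants: 5 methyl (5Z)-6-[(4S)-2,2-dimethyl-1,3-dioxolan-4-yl]hex-5-enoate
Product: 6 methyl (5Z,7S)-7,8-dihydroxyoct-5-enoate
Conditions: AcOH/H2O 4:1, 40 °C
Reagents that add atoms: none
Why: Acid-catalysed acetal hydrolysis frees the 7,8-diol while the methyl ester, the Z alkene and C7 are inert to warm aqueous acetic acid.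

**Step 3**
Reactants: 6 methyl (5Z,7S)-7,8-dihydroxyoct-5-enoate
Product: 7 methyl (5Z,7S)-7,8-bis(tert-butyldimethylsilyloxy)oct-5-enoate
Conditions: TBSCl, imidazole, DMF, 23 °C
Reagents that add atoms: tert-butyldimethylsilyl chloride CC(C)(C)[Si](C)(C)Cl
Why: Imidazole-promoted silylation protects both hydroxyls so that they can be told apart by steric demand in the next step.

**Step 4**
Reactants: 7 methyl (5Z,7S)-7,8-bis(tert-butyldimethylsilyloxy)oct-5-enoate
Product: 8 methyl (5Z,7S)-7-(tert-butyldimethylsilyloxy)-8-hydroxyoct-5-enoate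
Conditions: HF·pyridine, pyridine, THF, 0 °C
Reagents that add atoms: none
Why: Pyridine-buffered fluoride desilylation removes the less hindered primary silyl ether much faster than the secondary allylic one, a well-used steric differentiation.

**Step 5**
Reactants: 8 methyl (5Z,7S)-7-(tert-butyldimethylsilyloxy)-8-hydroxyoct-5-enoate
Product: 9 methyl (5Z,7S)-7-(tert-butyldimethylsilyloxy)-8-oxooct-5-enoate
Conditions: Dess-Martin periodinane, CH2Cl2, 0 °C to 23 °C; used at once
Reagents that add atoms: none
Why: Dess-Martin oxidation runs under nearly neutral conditions, so the alpha-silyloxy beta,gamma-unsaturated aldehyde should form without epimerisation at C7 or migration of the alkene.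

**Step 6**
Reactants: 10 3-bromofuran
Product: 12 3-chlorofuran, via 3-furyllithium 11 (not isolated)
Conditions: n-BuLi, Et2O, −78 °C; C2Cl6, −78 °C to 0 °C; fractional distillation
Reagents that add atoms: hexachloroethane ClC(Cl)(Cl)C(Cl)(Cl)Cl
Why: Bromine-lithium exchange at low temperature gives 3-furyllithium without migration of the metal, and the positive-chlorine donor C2Cl6 chlorinates it (halogen-metal exchange followed by electrophilic chlorination).

**Step 7**
Reactants: 12 3-chlorofuran
Product: 13 2-bromo-3-chlorofuran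
Conditions: NBS, DMF, 0 °C to 23 °C
Reagents that add atoms: N-bromosuccinimide O=C1CCC(=O)N1Br
Why: Electrophilic aromatic bromination goes to the alpha position next to the halogen, as in the analogous bromination of 3-bromofuran, and the bromine serves first as blocking group for C2 and later as the handle for metalation.

**Step 8**
Reactants: 14 (Z)-oct-2-en-1-ol
Product: 15 (Z)-1-bromooct-2-ene
Conditions: CBr4, PPh3, CH2Cl2, 0 °C
Reagents that add atoms: tetrabromomethane BrC(Br)(Br)Br
Why: The Appel reaction converts the primary allylic alcohol by SN2 at low temperature with retention of the Z geometry.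

**Step 9**
Reactants: 13 2-bromo-3-chlorofuran; 15 (Z)-1-bromooct-2-ene
Product: 17 2-bromo-3-chloro-5-[(Z)-oct-2-en-1-yl]furan, via 5-lithiofuran 16 (not isolated)
Conditions: 13 added to LiN(CHMe2)2, THF, −78 °C; then 15, DMPU, −78 °C to −30 °C
Reagents that add atoms: none
Why: Deprotonation takes the only remaining alpha hydrogen (C5) and the furyllithium is alkylated by SN2 at the primary allylic bromide, as in the usual allylation of 2-furyllithiums.

**Step 10**
Reactants: 17 2-bromo-3-chloro-5-[(Z)-oct-2-en-1-yl]furan; 9 methyl (5Z,7S)-7-(tert-butyldimethylsilyloxy)-8-oxooct-5-enoate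
Product: 19 methyl (5Z,7S,8RS)-7-(tert-butyldimethylsilyloxy)-8-{3-chloro-5-[(Z)-oct-2-en-1-yl]furan-2-yl}-8-hydroxyoct-5-enoate, via 2-lithiofuran 18 (not isolated)
Conditions: n-BuLi, THF, −78 °C; 9, −78 °C; AcOH quench at −78 °C
Reagents that add atoms: none
Why: Fast bromine-lithium exchange at the alpha carbon (the chlorine is inert) gives the 2-furyllithium without deprotonation of the doubly activated CH2, its 1,2-addition to the aldehyde outruns attack on the ester at low temperature, and the new C8 carbinol centre may form as a mixture because it is erased in the next step.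

**Step 11**
Reactants: 19 methyl (5Z,7S,8RS)-7-(tert-butyldimethylsilyloxy)-8-{3-chloro-5-[(Z)-oct-2-en-1-yl]furan-2-yl}-8-hydroxyoct-5-enoate
Product: 22 methyl (5Z,7S,8R,12S,14Z)-7-(tert-butyldimethylsilyloxy)-10-chloro-12-hydroxy-9-oxoprosta-5,10,14-trien-1-oate, via keto dienol 20 (not isolated), via 8-epimer 21 (not isolated)
Conditions: Dy(OTf)3 (10 mol %), t-BuOH/H2O 5:1, 70 °C; then 0 °C, Et3N (0.5 equiv), 23 °C
Reagents that add atoms: water O
Why: Dy(OTf)3 ionises the C8 carbinol of either epimer to a furan-stabilised cation, water adds at furan C5 (C12) and the resulting hemiketal opens to keto dienol 20, whose protonated form is a 1,4-dihydroxypentadienyl cation over C8-C12 that closes the C8-C12 bond. The closest known reaction is the Piancatelli rearrangement of 5-alkyl-2-furylcarbinols to 4-alkyl-4-hydroxy-5-substituted cyclopent-2-enones, a relative of the Nazarov cyclisation. The one ring is closed by a thermal 4π-conrotatory electrocyclisation, which in aldol terms is a 5-(enolendo)-exo-trig attack of enol carbon C8 on the activated C12 ketone. C12 is set here: the C10 chlorine pushes C7 to the outside position on C8, the C12 hydroxyl takes the outside position as is usual for this rearrangement, and with H7 eclipsing the C8=C9 bond (A(1,3) strain against O9, no chelation or hydrogen bond to the silyl ether) the new bond should form anti to the C6 alkenyl carbon and give (7S,8S,12S)-21 with hydroxyl and C7 trans. C8 is then set under thermodynamic control, because Et3N can enolise only C8-H and reprotonation places the branched C7 substituent trans to the octenyl chain and cis to the small hydroxyl, which is the (8R) configuration of 22, while quaternary C12 cannot change. The step needs regioselectivity between the two flanks of the latent enedione, and the substrate secures it because the enol is born only at C8=C9 from the carbinol carbon, so the doubly activated C13 methylene is never enolised, the open chloro-enedione never accumulates, and both Z alkenes, the ester and the vinylic chloride stay out of the reaction.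

**Step 12**
Reactants: 22 methyl (5Z,7S,8R,12S,14Z)-7-(tert-butyldimethylsilyloxy)-10-chloro-12-hydroxy-9-oxoprosta-5,10,14-trien-1-oate
Product: 23 methyl (5Z,7S,8R,12S,14Z)-10-chloro-7,12-dihydroxy-9-oxoprosta-5,10,14-trien-1-oate
Conditions: HF·pyridine, THF, 0 °C to 23 °C
Reagents that add atoms: none
Why: Fluoride cleavage of the secondary silyl ether under mildly acidic conditions avoids enolate formation, so the beta-hydroxy ketone, the chloroenone and the tertiary alcohol should survive.

**Step 13**
Reactants: 23 methyl (5Z,7S,8R,12S,14Z)-10-chloro-7,12-dihydroxy-9-oxoprosta-5,10,14-trien-1-oate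
Product: 24 punaglandin 8
Conditions: Ac2O, pyridine, CH2Cl2, 0 °C
Reagents that add atoms: acetic anhydride CC(=O)OC(C)=O
Why: Acylation with Ac2O in pyridine without an acyl-transfer catalyst is selective for the secondary C7 hydroxyl over the hindered tertiary C12 hydroxyl, and the low temperature disfavours loss of acetic acid across C7-C8.

**Compound list**

1 | (R)-2,2-dimethyl-1,3-dioxolane-4-carbaldehyde | CC1(C)OC[C@H](C=O)O1 | starting material
2 | (4-carboxybutyl)triphenylphosphonium bromide | OC(=O)CCCC[P+](c1ccccc1)(c1ccccc1)c1ccccc1.[Br-] | starting material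
3 | sodium 5-(triphenylphosphoranylidene)pentanoate | [Na+].[O-]C(=O)CCCC=P(c1ccccc1)(c1ccccc1)c1ccccc1 | intermediate
4 | sodium (5Z)-6-[(4S)-2,2-dimethyl-1,3-dioxolan-4-yl]hex-5-enoate | [Na+].CC1(C)OC[C@H](/C=C\CCCC([O-])=O)O1 | intermediate
5 | methyl (5Z)-6-[(4S)-2,2-dimethyl-1,3-dioxolan-4-yl]hex-5-enoate | CC1(C)OC[C@H](/C=C\CCCC(=O)OC)O1 | intermediate
6 | methyl (5Z,7S)-7,8-dihydroxyoct-5-enoate | OC[C@@H](O)/C=C\CCCC(=O)OC | intermediate
7 | methyl (5Z,7S)-7,8-bis(tert-butyldimethylsilyloxy)oct-5-enoate | CC(C)(C)[Si](C)(C)OC[C@@H](O[Si](C)(C)C(C)(C)C)/C=C\CCCC(=O)OC | intermediate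
8 | methyl (5Z,7S)-7-(tert-butyldimethylsilyloxy)-8-hydroxyoct-5-enoate | OC[C@@H](O[Si](C)(C)C(C)(C)C)/C=C\CCCC(=O)OC | intermediate
9 | methyl (5Z,7S)-7-(tert-butyldimethylsilyloxy)-8-oxooct-5-enoate | O=C[C@@H](O[Si](C)(C)C(C)(C)C)/C=C\CCCC(=O)OC | intermediate
10 | 3-bromofuran | Brc1ccoc1 | starting material
11 | 3-furyllithium | [Li]c1ccoc1 | intermediate
12 | 3-chlorofuran | Clc1ccoc1 | intermediate
13 | 2-bromo-3-chlorofuran | Clc1ccoc1Br | intermediate
14 | (Z)-oct-2-en-1-ol | CCCCC/C=C\CO | starting material
15 | (Z)-1-bromooct-2-ene | CCCCC/C=C\CBr | intermediate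
16 | (5-bromo-4-chlorofuran-2-yl)lithium | [Li]c1cc(Cl)c(Br)o1 | intermediate
17 | 2-bromo-3-chloro-5-[(Z)-oct-2-en-1-yl]furan | CCCCC/C=C\Cc1cc(Cl)c(Br)o1 | intermediate
18 | {3-chloro-5-[(Z)-oct-2-en-1-yl]furan-2-yl}lithium | CCCCC/C=C\Cc1cc(Cl)c([Li])o1 | intermediate
19 | methyl (5Z,7S,8RS)-7-(tert-butyldimethylsilyloxy)-8-{3-chloro-5-[(Z)-oct-2-en-1-yl]furan-2-yl}-8-hydroxyoct-5-enoate (both C8 epimers, C8 left open) | CCCCC/C=C\Cc1cc(Cl)c(C(O)[C@@H](O[Si](C)(C)C(C)(C)C)/C=C\CCCC(=O)OC)o1 | intermediate
20 | methyl (5Z,7S,8Z,10E,14Z)-7-(tert-butyldimethylsilyloxy)-10-chloro-9-hydroxy-12-oxoicosa-5,8,10,14-tetraenoate (C9 and C12 cis on the C10=C11 bond) | CCCCC/C=C\CC(=O)/C=C(Cl)\C(O)=C\[C@@H](O[Si](C)(C)C(C)(C)C)/C=C\CCCC(=O)OC | intermediate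
21 | methyl (5Z,7S,8S,12S,14Z)-7-(tert-butyldimethylsilyloxy)-10-chloro-12-hydroxy-9-oxoprosta-5,10,14-trien-1-oate (hydroxyl trans to C7) | CCCCC/C=C\C[C@@]1(O)C=C(Cl)C(=O)[C@H]1[C@H](/C=C\CCCC(=O)OC)O[Si](C)(C)C(C)(C)C | intermediate
22 | methyl (5Z,7S,8R,12S,14Z)-7-(tert-butyldimethylsilyloxy)-10-chloro-12-hydroxy-9-oxoprosta-5,10,14-trien-1-oate (hydroxyl cis to C7) | CCCCC/C=C\C[C@@]1(O)C=C(Cl)C(=O)[C@@H]1[C@H](/C=C\CCCC(=O)OC)O[Si](C)(C)C(C)(C)C | intermediate
23 | methyl (5Z,7S,8R,12S,14Z)-10-chloro-7,12-dihydroxy-9-oxoprosta-5,10,14-trien-1-oate | CCCCC/C=C\C[C@@]1(O)C=C(Cl)C(=O)[C@@H]1[C@H](/C=C\CCCC(=O)OC)O | intermediate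
24 | punaglandin 8, methyl (5Z,7S,8R,12S,14Z)-7-acetoxy-10-chloro-12-hydroxy-9-oxoprosta-5,10,14-trien-1-oate | CCCCC/C=C\C[C@@]1(O)C=C(Cl)C(=O)[C@@H]1[C@H](/C=C\CCCC(=O)OC)OC(C)=O | target

**Step count**

Total step count: 13. Longest linear sequence: 9 steps (steps 1-5 and 10-13).

**Steps most likely to fail**

**1. Step 11.**
- Possible failures at the cation stage: a 1,2-hydride shift from C7, proton loss from C13, or loss of the silyl group in the warm aqueous Lewis acid, which would open a hydrogen-bonded rotamer and reverse the facial bias.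
- Possible failures in closure and equilibration: weak facial selectivity of the closure, closure with the C12 oxygen inside, or beta-elimination of silanol during the C8 equilibration.
- Fallback: this uses known chemistry (furan photooxygenation followed by intramolecular aldol addition). It sets out from alcohol 8 and bromofuran 17 and comes back at 22.
  - Alcohol 8 is converted with Tf2O and 2,6-lutidine (CH2Cl2, −78 °C) into the primary triflate F1.
  - F1 is displaced at −78 °C by furyllithium 18 (made from 17 as in step 10) to give the 2-alkylfuran F2, in which C8 is a CH2 group.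
  - Sensitised photooxygenation (O2, 5,10,15,20-tetraphenylporphyrin, visible light, CH2Cl2/MeOH, −20 °C) and reduction with Me2S open the furan to the cis-enedione F3.
  - Brief exposure to EtN(CHMe2)2 in CH2Cl2 closes the same C8-C12 bond by aldol addition under thermodynamic control. This favours the trans arrangement of the two chains and gives 22 after chromatographic removal of any C12 diastereomer.

**2. Step 9.**
- Possible failures: bromine scrambling between lithiated and neutral bromofurans on warming, SN2' attack on the allylic bromide, or erosion of the Z geometry.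
- Fallback: it sets out from 12 and comes back at 17, with silicon in place of bromine as the blocking group.
  - 12 is lithiated at C2 with LiN(CHMe2)2 and quenched with Me3SiCl to give the silyl-blocked chlorofuran F4.
  - n-BuLi then removes the only alpha hydrogen left, and alkylation with 15 gives the octenyl silylfuran F5.
  - Ipso-bromodesilylation with NBS in MeCN at 0 °C returns 17.

**3. Step 10.**
- Possible failures: epimerisation of the labile aldehyde by the basic organolithium, 1,2-migration of the silyl group in the lithium alkoxide, or attack on the ester.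
- Fallback: it sets out from 17 and 9 and comes back at 19, with a non-basic organochromium nucleophile.
  - Furyllithium 18 made from 17 is quenched with I2 to give the iodofuran F6.
  - F6 is coupled with 9 by CrCl2 and catalytic NiCl2 in DMF at 23 °C (Nozaki-Hiyama-Kishi reaction) to give 19.

**Further compounds**

F1 | step 11 | methyl (5Z,7S)-7-(tert-butyldimethylsilyloxy)-8-(trifluoromethylsulfonyloxy)oct-5-enoate | O=S(=O)(OC[C@@H](O[Si](C)(C)C(C)(C)C)/C=C\CCCC(=O)OC)C(F)(F)F
F2 | step 11 | methyl (5Z,7R)-7-(tert-butyldimethylsilyloxy)-8-{3-chloro-5-[(Z)-oct-2-en-1-yl]furan-2-yl}oct-5-enoate (same spatial arrangement at C7, descriptor changes) | CCCCC/C=C\Cc1cc(Cl)c(C[C@@H](O[Si](C)(C)C(C)(C)C)/C=C\CCCC(=O)OC)o1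
F3 | step 11 | methyl (5Z,7R,10E,14Z)-7-(tert-butyldimethylsilyloxy)-10-chloro-9,12-dioxoicosa-5,10,14-trienoate (acyl groups cis) | CCCCC/C=C\CC(=O)/C=C(Cl)\C(=O)C[C@@H](O[Si](C)(C)C(C)(C)C)/C=C\CCCC(=O)OC
F4 | step 9 | (3-chlorofuran-2-yl)trimethylsilane | C[Si](C)(C)c1occc1Cl
F5 | step 9 | {3-chloro-5-[(Z)-oct-2-en-1-yl]furan-2-yl}trimethylsilane | CCCCC/C=C\Cc1cc(Cl)c([Si](C)(C)C)o1
F6 | step 10 | 3-chloro-2-iodo-5-[(Z)-oct-2-en-1-yl]furan | CCCCC/C=C\Cc1cc(Cl)c(I)o1
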